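1. Decide first whether the charge matters, since that says whether one curve or three must be reckoned.

| flask | substrate | remark | time |
|---|---|---|---|
| Friday's | 6.4 mM | run made earlier |  |
| Wednesday's | 30 mM | run made earlier |  |
| theta | 5.0 mM |  | 2.0 min |
| beta | 10 mM |  | 2.0 min |
| eta | 20 mM |  | 2.0 min |

- Friday's (time / s: target / %, side product / %, substrate / %): 10.0: 11, 5, 27; 12.0: 10, 3, 20; 25.0: 9, 13, 7; 40.0: 10, 20, 1; 50.0: 7, 25, 5; 60.0: 11, 33, 3; 80.0: 9, 42, 0
- Wednesday's (time / s: target / %, side product / %, substrate / %): 10.0: 7, 4, 27; 15.0: 14, 9, 18; 25.0: 7, 12, 2; 40.0: 12, 26, 3; 60.0: 8, 31, 0; 80.0: 10, 40, 6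

(scatter of a reading: 2 percentage points)

1. share of target in all that became target or side product for theta, beta, eta, in this order
2. how that number moves from the first to the last of them (rises all the way / rises, then falls / falls, then rises / falls all the way / hardly changes)

- the numbers in the tables scatter by 2 percentage points (one standard deviation)
- "hardly changes" means that all values lie within two and a half points (for a concentration: within two and a half percent of the largest)

2. Compare the two runs. With charges of 6.4 mM on Friday and 30 mM on Wednesday, substrate at 10.0 s reads 27 % and 27 %, and side product at 80.0 s reads 42 % and 40 %, a gap within the scatter of 2 percentage points. So reckon one curve for theta, beta and eta.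

3. Read the substrate's first-order loss from Friday's reading at 10.0 s: 0.131 s⁻¹. By 25.0 s substrate reads 7 % on Friday and 2 % on Wednesday, yet side product keeps rising.

4. Add the three species and average the two runs. Unseen are 75.0 % of the charge at 25.0 s and 46.5 % at 80.0 s. Call this the pool.

5. Read from these two sums, the pool falls at 0.00869 s⁻¹, a half-life of 1.33 min. Call this rate the drain constant, the fraction of the pool passing to side product each second. It is far slower than the substrate's loss, so from 40.0 s on, with substrate reading 1 % on Friday and 3 % on Wednesday, take the drain as the rate-limiting step for side product.

6. Way one: run the pool on to 2.0 min, which leaves 32.8 %. Hold target at 9.57 %, my mean of the readings from 40.0 s on. Side product is then 57.6 %, and the share 14.3 %.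

7. Way two: extend the straight rise of the mean side product from 12.5 % to 41.0 %. That gives 61.7 % and a share of 13.4 %.

8. The two ways part by 4.1 points, and the line cheats: it keeps one rate although the pool feeding that rate has shrunk. Commit to way one.

9. The forecast, above my share, gives 15 %, 15 % and 15 %, hardly changes, holding that “nothing depends on concentration”.

10. Theta, beta and eta give 10.3 %, 10.3 % and 10.3 %: the share hardly changes.

    substrate ⇌ target (K = 2.20, k = 0.0180 s⁻¹)
    substrate → side product (k = 0.00150 s⁻¹)
    intermediate → side product (k = 0.00820 s⁻¹)
    substrate → intermediate (k = 0.110 s⁻¹)
    2 substrate → self-condensation product (k = 1.40 × 10⁻⁴ M⁻¹ s⁻¹)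

In theta the intermediate, the pool, is made 13.8 times faster than it is used up at 0.100 min, but at 2.00 min its making is 0.147 of its use, each step taken net, so the making falls below the use between these times. At 2.00 min theta holds 6.30 % target, down from 9.57 % at 1.00 min, and 54.9 % side product against my reckoned 57.6 %. In eta the drain constant reckons the 58.4 % of intermediate at 1.00 min on to 34.7 % at 2.00 min, where eta holds 38.4 %.

The numbers in the tables were computed with constants of no real substance, and the scatter is random.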